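## The problem

Compound 19 is a chalcone whose ketone-bearing aryl group is ring A of a 2,2-dimethylchroman; ring B is the dihydropyran and ring C the 4-hydroxyphenyl group at the far end of the (E)-enone. Ring A carries four substituents on adjacent carbons (C4a alkyl, C5 methoxy, C8a ether oxygen, C8 acyl). Because C6 and C8 are both activated by the two oxygens, a late electrophilic acylation could not be trusted to choose C8. Ring B holds the gem-dimethyl ether carbon C2, the secondary carbinol C3 and the benzylic methylene C4. C3 is the only stereocentre (S) and nothing else in the molecule can direct it, so it must be set by a catalyst, an auxiliary or the chiral pool. It can epimerise in any precursor where it lies next to a carbonyl group, but not once it sits between quaternary C2 and the C4 methylene. The enone tolerates neither hydrogenation nor hydride or organometallic reagents and must therefore be made last; the tertiary alkyl aryl ether O1–C2, ortho to the ketone, also excludes strong Lewis acids late on. The enabling feature is the sequence O1–C8a–C4a–C4, the skeleton of an ortho-quinone methide with an unsubstituted methide carbon, joined to C3–C2, which can be an α-oxy enolate if C2 is held as a lactone carbonyl and later turned into CMe2.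

## Retrosynthesis

The Cα=Cβ bond of the enone is cut first, giving methyl ketone 16 and aldehyde 17. This aldol-type cut removes ring C and the only reduction-sensitive group in one move. The neighbouring cut at the aryl–carbonyl bond would need a cinnamoyl electrophile and a regioselective acylation of ring A. The forward condensation must tolerate a free secondary alcohol and a free phenol and give the E isomer.

Ketone 16 is traced to benzyl ether 15, and the C8–acetyl bond of 15 is cut to aryllithium 14, which comes from aryl bromide 13. A bromine at C8 fixes the acylation site beyond doubt, which a Friedel–Crafts reaction on the bromine-free chroman would not. The benzyl ether must go before the enone exists, so hydrogenolysis is placed between acylation and condensation.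

In 13 the O1–C2 ether bond is cut to phenol-carbinol 12, and both C2–methyl bonds of 12 are cut to lactone 10 (through ketone 11). This turns the gem-dimethyl ether carbon into a carboxyl carbon, the oxidation level at which C3–C2 can act as an enolate. The forward steps are a double methyl addition without loss of configuration at C3 and a cyclodehydration through the tertiary cation that leaves C3 untouched.

Lactone 10 is cut at C3–C4 and at the acyl O1–C2 bond to ortho-quinone methide 9 and an α-benzyloxy acyl donor, acyl imidazole 8. This is the only cut that forms ring B and the stereocentre together from two achiral pieces. Cutting C4–C4a (enolate benzylation and separate lactonisation) or using a C3=C4 oxidation would need more steps or an auxiliary. Quinone methide 9 is released in the flask from silyl ether 6. The forward reaction must control the enolate face with a chiral carbene and trap 9 before it oligomerises.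

Bromide 6 goes back through alcohol 5 and aldehyde 4 to salicylaldehyde 3, and the formyl C–C bond of 3 is cut to phenol 1 (through 2). In 1 the bromine blocks one ortho position, so formylation can only enter between hydroxyl and methoxy, and the same bromine later marks C8. Acyl imidazole 8 comes from acid chloride 7. Compounds 1, 7 and 17 are commercial.

## Roads not taken

Alternative 1: Both bonds at the ketone carbon are cut, giving the silyl-protected aryl bromide A2, carbon monoxide A3 and 4-acetoxystyrene A4. Zerovalent palladium would insert into the C8–Br bond, take up A3, add across A4 and eliminate β-hydride to give the protected chalcone A1.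
- Merits: the enone is assembled convergently with its E geometry, and no aryllithium, hydrogenolysis or aldol step is needed.
- Weak points: A2 is electron-rich and ortho-alkoxylated, so oxidative addition is slow and is slowed further under A3. The direct Heck product without A3 is a likely competitor. The aryl acetate is exposed to the base, and two protecting groups remain to be removed from A1.
- Comparison: this road leaves the C3 question unanswered, since A2 must still be made in enantiopure form. It would save at most one step over steps 9 to 11. Against that saving the chosen plan sets three routine operations that need no pressure equipment. Bromide 13 could still be tried in such a coupling.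

Alternative 2: Ring A is built from an open chain by cutting the C7–C8 bond. Under Mg(OMe)2 the C2 carbanion of the dioxo ester A6 would add to its own methoxyenone terminus, lose methanol and aromatise to benzoate A5.
- Merits: all four contiguous substituents of ring A arrive with no regiochemical question, and the stereocentre comes from a dioxolane of dependable origin. Here this road is at least as secure as the chosen one.
- Weak points: A6 is a branched, enolisable polycarbonyl chain. Its assembly needs several acylations with C- against O-selectivity problems, and the cyclisation competes with pyranone formation. After A5, selective O-methylation, acetal removal, chroman closure and conversion of the ester into the enone are all still to come.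
- Comparison: the route is clearly longer. The chosen plan matches its regiochemical security with commercial phenol 1, which has only one free ortho position, and sets C3 by catalysis in the ring-forming step.

Alternative 3: Ring B is cut at C4–C4a and O1–C2. The phenol A9 would be converted into aryl propargyl ether A8, and heating would trigger a [3,3] shift, a 1,5-hydrogen shift and an oxa-6π electrocyclisation to chromene A7. Asymmetric epoxidation of the C3=C4 bond (Jacobsen epoxidation) would give epoxide A10, and hydride opening at C4 followed by condensation with 17 would finish the synthesis.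
- Merits: A9 is cheap, only one ortho position is free so the cascade is regiochemically fixed, and 2,2-dimethylchromenes are among the best substrates for this epoxidation. The route needs about half as many steps as the chosen one, and its asymmetric step has closer precedent.
- Weak points: oxygen is put on C4 only to be removed. That removal must happen at a benzylic carbon made cation-prone by the C5 methoxy group, where ionisation and hydride shift to a chromanone would destroy C3. It must also be done beside an aryl ketone that hydride or hydrogen can reduce, so protection or re-oxidation may be needed.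
- Comparison: on step count and precedent this road is ahead. The chosen plan sets against it a C4 that is a methylene from the start, no reductive chemoselectivity problem, and a stereocentre formed in the same event that builds ring B.

Key step: step 6

Assumption: the (5aR,10bS) antipode of the aminoindanol-derived triazolium salt is taken to leave open the enolate face that leads to (3S)-10; if the sense of induction is the opposite, the (5aS,10bR) salt is used and nothing else changes.

## Route

Step 1
Reactants: 1 2-bromo-5-methoxyphenol
Product: 3 3-bromo-2-hydroxy-6-methoxybenzaldehyde, via magnesium salt of 6-bromo-2-(hydroxymethyl)-3-methoxyphenol 2 (not isolated)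
Conditions: MgCl2, Et3N, (CH2O)n, THF, reflux; 1 M HCl
Reagents that add atoms: paraformaldehyde (formaldehyde), C=O
Why: Magnesium-mediated ortho-formylation (Casnati–Skattebøl reaction): the magnesium phenoxide delivers formaldehyde to the only free ortho carbon of 1, and benzylic alkoxide 2 is oxidised in the flask by hydride transfer to a second formaldehyde; the adjacent methoxy group adds electron density at that carbon, and 2-bromophenols are standard substrates.

Step 2
Reactants: 3 3-bromo-2-hydroxy-6-methoxybenzaldehyde
Product: 4 3-bromo-2-{[tert-butyl(dimethyl)silyl]oxy}-6-methoxybenzaldehyde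
Conditions: TBSCl, imidazole, DMF, rt
Reagents that add atoms: TBSCl (tert-butyldimethylsilyl chloride), CC(C)(C)[Si](C)(C)Cl
Why: Standard phenol silylation; the flanked, hydrogen-bonded hydroxyl reacts more slowly than usual but imidazole in DMF is the usual remedy, and the aryl silyl ether is the fluoride trigger for the key step.

Step 3
Reactants: 4 3-bromo-2-{[tert-butyl(dimethyl)silyl]oxy}-6-methoxybenzaldehyde
Product: 5 (3-bromo-2-{[tert-butyl(dimethyl)silyl]oxy}-6-methoxyphenyl)methanol
Conditions: NaBH4, THF/MeOH, −10 °C; sat. NH4Cl
Reagents that add atoms: none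
Why: Borohydride reduction of an aromatic aldehyde; low temperature and a buffered quench keep the benzylic alkoxide from taking the silyl group from the phenolic oxygen.

Step 4
Reactants: 5 (3-bromo-2-{[tert-butyl(dimethyl)silyl]oxy}-6-methoxyphenyl)methanol
Product: 6 {[6-bromo-2-(bromomethyl)-3-methoxyphenyl]oxy}(tert-butyl)dimethylsilane (fragment 1)
Conditions: CBr4, PPh3, CH2Cl2, 0 °C
Reagents that add atoms: CBr4, BrC(Br)(Br)Br
Why: Appel reaction: bromide displaces the alkoxyphosphonium ion of the primary benzylic alcohol under neutral conditions that leave the aryl silyl ether intact; the electron-rich bromide is used without long storage.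

Step 5
Reactants: 7 (benzyloxy)acetyl chloride
Product: 8 2-(benzyloxy)-1-(1H-imidazol-1-yl)ethanone (fragment 2)
Conditions: imidazole (2.1 equiv), CH2Cl2, 0 °C to rt
Reagents that add atoms: imidazole, c1c[nH]cn1
Why: N-Acylation of imidazole by an acid chloride, the second equivalent of imidazole taking up HCl; the acyl imidazole is the acyl donor the carbene needs and is kept dry.

Step 6
Reactants: 6 {[6-bromo-2-(bromomethyl)-3-methoxyphenyl]oxy}(tert-butyl)dimethylsilane (fragment 1), 8 2-(benzyloxy)-1-(1H-imidazol-1-yl)ethanone (fragment 2)
Product: 10 (3S)-3-(benzyloxy)-8-bromo-5-methoxy-3,4-dihydro-2H-chromen-2-one, via ortho-quinone methide 9 (not isolated)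
Conditions: 8 (2 equiv), (5aR,10bS)-2-(2,4,6-trimethylphenyl)-5a,10b-dihydro-4H,6H-indeno[2,1-b][1,2,4]triazolo[4,3-d][1,4]oxazin-2-ium tetrafluoroborate (20 mol %), CsF, 18-crown-6, THF, 0 °C; pH 7 buffer
Reagents that add atoms: none
Why: Fluoride attacks silicon of 6 and the freed phenoxide expels the benzylic bromide by 1,4-elimination, giving ortho-quinone methide 9 at low stationary concentration. In parallel the carbene is acylated by 8 with loss of imidazolide, and α-deprotonation of the acyl azolium gives the (Z)-α-benzyloxy azolium enolate. Its α-carbon adds to the exocyclic methylene of 9 (C3–C4), driven by re-aromatisation, and the resulting phenoxide attacks the acyl azolium in a 6-exo-trig acyl substitution (O1–C2) that closes the lactone and returns the carbene, a stepwise formal [4+2] annulation. The closest known reaction type is the fluoride/carbene dual activation that joins silylated 2-(bromomethyl)phenols and acyl imidazoles to 3-substituted dihydrocoumarins, applied here to an α-alkoxy acyl donor. C3 is the only new stereocentre and is fixed in the C–C bond formation: the fused indane of the catalyst screens one face of the planar enolate so that 9 approaches the open face, and the unsubstituted methide carbon raises no diastereomer question. The step needs enantiofacial control, which rests on the catalyst, and capture of 9 by the enolate ahead of imidazole, fluoride or a second molecule of 9, which rests on slow heterogeneous release by CsF and the excess of 8. The α-alkoxy aryl lactone can epimerise under base, so the mixture is kept cold, buffered as soon as 6 is consumed, and 10 is carried on at once.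

Step 7
Reactants: 10 (3S)-3-(benzyloxy)-8-bromo-5-methoxy-3,4-dihydro-2H-chromen-2-one
Product: 12 2-[(2S)-2-(benzyloxy)-3-hydroxy-3-methylbutyl]-6-bromo-3-methoxyphenol, via methyl ketone 11 (not isolated)
Conditions: MeMgBr (4 equiv), THF, −78 to 0 °C; sat. NH4Cl
Reagents that add atoms: MeMgBr, C[Mg]Br
Why: Double Grignard addition to an aryl ester: the first methyl opens the lactone to ketone 11, held as a magnesium chelate with the α-benzyloxy oxygen, and the second gives the tertiary alkoxide; fast addition in the cold outruns deprotonation at C3, which is no longer acidic after this step.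

Step 8
Reactants: 12 2-[(2S)-2-(benzyloxy)-3-hydroxy-3-methylbutyl]-6-bromo-3-methoxyphenol
Product: 13 (3S)-3-(benzyloxy)-8-bromo-5-methoxy-2,2-dimethyl-3,4-dihydro-2H-chromene
Conditions: TsOH·H2O (10 mol %), toluene, 60 °C
Reagents that add atoms: none
Why: Acid-catalysed cyclodehydration, the classical closure of 2,2-dimethylchromans: the tertiary alcohol ionises and the phenol oxygen captures the cation through a six-membered transition state to form O1–C2; no bond to C3 is broken, so its configuration is retained.

Step 9
Reactants: 13 (3S)-3-(benzyloxy)-8-bromo-5-methoxy-2,2-dimethyl-3,4-dihydro-2H-chromene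
Product: 15 1-[(3S)-3-(benzyloxy)-5-methoxy-2,2-dimethyl-3,4-dihydro-2H-chromen-8-yl]ethanone, via aryllithium 14 (not isolated)
Conditions: n-BuLi, THF, −78 °C; MeC(O)N(OMe)Me, −78 to 0 °C; sat. NH4Cl
Reagents that add atoms: N-methoxy-N-methylacetamide, CC(=O)N(C)OC
Why: Bromine–lithium exchange is faster than any deprotonation at −78 °C, and aryllithium 14 is acylated by the Weinreb amide through a chelated tetrahedral intermediate that releases the ketone only on work-up, so no tertiary alcohol forms; the bromine makes C8 the only possible site.

Step 10
Reactants: 15 1-[(3S)-3-(benzyloxy)-5-methoxy-2,2-dimethyl-3,4-dihydro-2H-chromen-8-yl]ethanone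
Product: 16 1-[(3S)-3-hydroxy-5-methoxy-2,2-dimethyl-3,4-dihydro-2H-chromen-8-yl]ethanone
Conditions: H2 (1 atm), Pd/C (10% Pd on carbon), EtOAc, rt
Reagents that add atoms: none
Why: Hydrogenolysis of a benzyl ether; at one atmosphere in a neutral solvent the electron-rich aryl methyl ketone is reduced far more slowly than the O-benzyl bond is cleaved, and the reaction is stopped after one equivalent of hydrogen.

Step 11
Reactants: 16 1-[(3S)-3-hydroxy-5-methoxy-2,2-dimethyl-3,4-dihydro-2H-chromen-8-yl]ethanone, 17 4-hydroxybenzaldehyde
Product: 19 (2E)-1-[(3S)-3-hydroxy-5-methoxy-2,2-dimethyl-3,4-dihydro-2H-chromen-8-yl]-3-(4-hydroxyphenyl)prop-2-en-1-one, via aldol adduct 18 (not isolated)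
Conditions: 17 (1.5 equiv), KOH (50% aq.), EtOH, rt to 40 °C; 1 M HCl to pH 5
Reagents that add atoms: none
Why: Claisen–Schmidt condensation: the enolate of 16 adds to 17 and aldol 18 loses water by E1cB elimination to the conjugated (E)-enone, the thermodynamically favoured geometry; the ketone has no free ortho hydroxyl, so no flavanone can form, and C3 carries no acidic hydrogen.

## Compound list

1 | 2-bromo-5-methoxyphenol | COc1ccc(Br)c(O)c1 | starting material
2 | 6-bromo-2-(hydroxymethyl)-3-methoxyphenol (magnesium salt in the flask, not isolated) | COc1ccc(Br)c(O)c1CO | intermediate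
3 | 3-bromo-2-hydroxy-6-methoxybenzaldehyde | COc1ccc(Br)c(O)c1C=O | intermediate
4 | 3-bromo-2-{[tert-butyl(dimethyl)silyl]oxy}-6-methoxybenzaldehyde | COc1ccc(Br)c(O[Si](C)(C)C(C)(C)C)c1C=O | intermediate
5 | (3-bromo-2-{[tert-butyl(dimethyl)silyl]oxy}-6-methoxyphenyl)methanol | COc1ccc(Br)c(O[Si](C)(C)C(C)(C)C)c1CO | intermediate
6 | {[6-bromo-2-(bromomethyl)-3-methoxyphenyl]oxy}(tert-butyl)dimethylsilane (fragment 1) | COc1ccc(Br)c(O[Si](C)(C)C(C)(C)C)c1CBr | intermediate
7 | (benzyloxy)acetyl chloride | O=C(Cl)COCc1ccccc1 | starting material
8 | 2-(benzyloxy)-1-(1H-imidazol-1-yl)ethanone (fragment 2) | O=C(COCc1ccccc1)n1ccnc1 | intermediate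
9 | 2-bromo-5-methoxy-6-methylidenecyclohexa-2,4-dien-1-one (ortho-quinone methide, not isolated) | C=C1C(=O)C(Br)=CC=C1OC | intermediate
10 | (3S)-3-(benzyloxy)-8-bromo-5-methoxy-3,4-dihydro-2H-chromen-2-one | COc1ccc(Br)c2c1C[C@H](OCc1ccccc1)C(=O)O2 | intermediate
11 | (3S)-3-(benzyloxy)-4-(3-bromo-2-hydroxy-6-methoxyphenyl)butan-2-one (magnesium phenoxide in the flask, not isolated) | COc1ccc(Br)c(O)c1C[C@H](OCc1ccccc1)C(C)=O | intermediate
12 | 2-[(2S)-2-(benzyloxy)-3-hydroxy-3-methylbutyl]-6-bromo-3-methoxyphenol | COc1ccc(Br)c(O)c1C[C@H](OCc1ccccc1)C(C)(C)O | intermediate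
13 | (3S)-3-(benzyloxy)-8-bromo-5-methoxy-2,2-dimethyl-3,4-dihydro-2H-chromene | COc1ccc(Br)c2c1C[C@H](OCc1ccccc1)C(C)(C)O2 | intermediate
14 | [(3S)-3-(benzyloxy)-5-methoxy-2,2-dimethyl-3,4-dihydro-2H-chromen-8-yl]lithium (not isolated) | COc1ccc([Li])c2c1C[C@H](OCc1ccccc1)C(C)(C)O2 | intermediate
15 | 1-[(3S)-3-(benzyloxy)-5-methoxy-2,2-dimethyl-3,4-dihydro-2H-chromen-8-yl]ethanone | COc1ccc(C(C)=O)c2c1C[C@H](OCc1ccccc1)C(C)(C)O2 | intermediate
16 | 1-[(3S)-3-hydroxy-5-methoxy-2,2-dimethyl-3,4-dihydro-2H-chromen-8-yl]ethanone | COc1ccc(C(C)=O)c2c1C[C@H](O)C(C)(C)O2 | intermediate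
17 | 4-hydroxybenzaldehyde | O=Cc1ccc(O)cc1 | starting material
18 | 3-hydroxy-3-(4-hydroxyphenyl)-1-[(3S)-3-hydroxy-5-methoxy-2,2-dimethyl-3,4-dihydro-2H-chromen-8-yl]propan-1-one (both carbinol epimers, not isolated) | COc1ccc(C(=O)CC(O)c2ccc(O)cc2)c2c1C[C@H](O)C(C)(C)O2 | intermediate
19 | (2E)-1-[(3S)-3-hydroxy-5-methoxy-2,2-dimethyl-3,4-dihydro-2H-chromen-8-yl]-3-(4-hydroxyphenyl)prop-2-en-1-one | COc1ccc(C(=O)/C=C/c2ccc(O)cc2)c2c1C[C@H](O)C(C)(C)O2 | target

## Step count and risks

Total: 11 steps. Longest linear sequence: 10 steps (steps 1 to 4 and 6 to 11, from 1); step 5 is the one-step side branch.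

**Key step, step 6.** Three things are most likely to go wrong:
- capture of the quinone methide by imidazole or by itself instead of by the enolate;
- weaker facial discrimination, because an alkoxy group replaces the alkyl group of the known donors;
- base-mediated epimerisation of the α-alkoxy aryl lactone before work-up.

The fallback makes the same two bonds in separate steps under auxiliary control. It sets out from 6 and 7 and comes back at 10. Acid chloride 7 acylates lithiated (4R)-4-benzyl-1,3-oxazolidin-2-one to give (4R)-4-benzyl-3-[(benzyloxy)acetyl]-1,3-oxazolidin-2-one F1. Its chelated sodium (Z)-enolate (NaN(SiMe3)2, THF, −78 °C) is alkylated by bromide 6 on the face away from the benzyl group (Evans glycolate alkylation). This gives (4R)-4-benzyl-3-[(2S)-2-(benzyloxy)-3-(3-bromo-2-{[tert-butyl(dimethyl)silyl]oxy}-6-methoxyphenyl)propanoyl]-1,3-oxazolidin-2-one F2. Bu4NF buffered with AcOH then frees the phenol, which attacks the exocyclic imide carbonyl, expels the auxiliary and closes lactone 10.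

**Step 8.** The tertiary cation lies next to the benzyloxy-bearing carbon. A 1,2-hydride shift to an oxocarbenium ion, or elimination towards C3, would divert material to a ketone. This would cost yield, though not the configuration of what does cyclise. The fallback closes O1–C2 through a mercurinium ion instead of a free cation. It sets out from 10 and comes back at 13.
- Aminolysis of 10 with N,O-dimethylhydroxylamine hydrochloride and i-PrMgCl gives (2S)-2-(benzyloxy)-3-(3-bromo-2-hydroxy-6-methoxyphenyl)-N-methoxy-N-methylpropanamide F3.
- MeMgBr converts F3 into ketone 11, this time isolated.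
- Wittig methylenation with excess Ph3P=CH2 in the cold gives 2-[(2S)-2-(benzyloxy)-3-methylbut-3-en-1-yl]-6-bromo-3-methoxyphenol F4.
- Hg(OCOCF3)2 induces 6-exo Markovnikov attack of the phenol on the alkene to give {[(3S)-3-(benzyloxy)-8-bromo-5-methoxy-2-methyl-3,4-dihydro-2H-chromen-2-yl]methyl}mercury trifluoroacetate F5, and NaBH4 replaces mercury by hydrogen to give 13.

**Step 7.** The Grignard reagent may deprotonate C3 of the aryl ester with expulsion of phenoxide (a ketene pathway), or enolise ketone 11. Either would stall the second addition and erode optical purity. The fallback sets out from 10 and comes back at 12. Acid-catalysed methanolysis (HCl, MeOH, rt) opens the lactone to methyl (2S)-2-(benzyloxy)-3-(3-bromo-2-hydroxy-6-methoxyphenyl)propanoate F6. Its methoxide leaving group does not support the ketene pathway. F6 then takes two methyl groups from the weakly basic organocerium reagent made from MeLi and CeCl3 to give 12.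

**Step 3.** The silyl group may migrate from the phenolic oxygen to the newly formed benzylic alkoxide, which the bromine-stabilised phenoxide leaving group would favour. The fallback sets out from 3 and comes back at 6. NaBH4 reduces 3 to diol 2, now isolated. Exhaustive silylation (TBSCl, imidazole) gives tert-butyl[(3-bromo-2-{[tert-butyl(dimethyl)silyl]oxy}-6-methoxyphenyl)methoxy]dimethylsilane F7. Ph3PBr2 in CH2Cl2 converts only the benzylic silyl ether into the bromide, leaving the aryl silyl ether in place, to give 6.

**Step 11.** Under KOH aldehyde 17 is present as its electron-rich phenoxide, so aldol addition may be sluggish. Forcing it invites Cannizzaro disproportionation and retro-aldol loss. The fallback sets out from 16 and comes back at 19. Condensation of 16 with commercial 4-(methoxymethoxy)benzaldehyde under the same base gives (2E)-1-[(3S)-3-hydroxy-5-methoxy-2,2-dimethyl-3,4-dihydro-2H-chromen-8-yl]-3-[4-(methoxymethoxy)phenyl]prop-2-en-1-one F8. Dilute HCl in MeOH at 40 °C removes the acetal without touching the tertiary ether and gives 19.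

## Further compounds

F1 | step 6 | (4R)-4-benzyl-3-[(benzyloxy)acetyl]-1,3-oxazolidin-2-one | O=C(COCc1ccccc1)N1C(=O)OC[C@H]1Cc1ccccc1
F2 | step 6 | (4R)-4-benzyl-3-[(2S)-2-(benzyloxy)-3-(3-bromo-2-{[tert-butyl(dimethyl)silyl]oxy}-6-methoxyphenyl)propanoyl]-1,3-oxazolidin-2-one | COc1ccc(Br)c(O[Si](C)(C)C(C)(C)C)c1C[C@H](OCc1ccccc1)C(=O)N1C(=O)OC[C@H]1Cc1ccccc1
F3 | step 8 | (2S)-2-(benzyloxy)-3-(3-bromo-2-hydroxy-6-methoxyphenyl)-N-methoxy-N-methylpropanamide | COc1ccc(Br)c(O)c1C[C@H](OCc1ccccc1)C(=O)N(C)OC
F4 | step 8 | 2-[(2S)-2-(benzyloxy)-3-methylbut-3-en-1-yl]-6-bromo-3-methoxyphenol | COc1ccc(Br)c(O)c1C[C@H](OCc1ccccc1)C(C)=C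
F5 | step 8 | {[(3S)-3-(benzyloxy)-8-bromo-5-methoxy-2-methyl-3,4-dihydro-2H-chromen-2-yl]methyl}mercury trifluoroacetate (both C2 epimers) | COc1ccc(Br)c2c1C[C@H](OCc1ccccc1)C(C)(C[Hg]OC(=O)C(F)(F)F)O2
F6 | step 7 | methyl (2S)-2-(benzyloxy)-3-(3-bromo-2-hydroxy-6-methoxyphenyl)propanoate | COc1ccc(Br)c(O)c1C[C@H](OCc1ccccc1)C(=O)OC
F7 | step 3 | tert-butyl[(3-bromo-2-{[tert-butyl(dimethyl)silyl]oxy}-6-methoxyphenyl)methoxy]dimethylsilane | COc1ccc(Br)c(O[Si](C)(C)C(C)(C)C)c1CO[Si](C)(C)C(C)(C)C
F8 | step 11 | (2E)-1-[(3S)-3-hydroxy-5-methoxy-2,2-dimethyl-3,4-dihydro-2H-chromen-8-yl]-3-[4-(methoxymethoxy)phenyl]prop-2-en-1-one | COc1ccc(C(=O)/C=C/c2ccc(OCOC)cc2)c2c1C[C@H](O)C(C)(C)O2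
A1 | alternative 1 | 4-{(1E)-3-[(3S)-3-{[tert-butyl(dimethyl)silyl]oxy}-5-methoxy-2,2-dimethyl-3,4-dihydro-2H-chromen-8-yl]-3-oxoprop-1-en-1-yl}phenyl acetate | COc1ccc(C(=O)/C=C/c3ccc(OC(C)=O)cc3)c2c1C[C@H](O[Si](C)(C)C(C)(C)C)C(C)(C)O2
A2 | alternative 1 | {[(3S)-8-bromo-5-methoxy-2,2-dimethyl-3,4-dihydro-2H-chromen-3-yl]oxy}(tert-butyl)dimethylsilane | COc1ccc(Br)c2c1C[C@H](O[Si](C)(C)C(C)(C)C)C(C)(C)O2
A3 | alternative 1 | carbon monoxide | [C-]#[O+]
A4 | alternative 1 | 4-ethenylphenyl acetate (4-acetoxystyrene) | CC(=O)Oc1ccc(C=C)cc1
A5 | alternative 2 | methyl 2,4-dihydroxy-3-{[(4S)-2,2,5,5-tetramethyl-1,3-dioxolan-4-yl]methyl}benzoate | COC(=O)c1ccc(O)c(C[C@@H]2OC(C)(C)OC2(C)C)c1O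
A6 | alternative 2 | methyl (6E)-7-methoxy-3,5-dioxo-4-{[(4S)-2,2,5,5-tetramethyl-1,3-dioxolan-4-yl]methyl}hept-6-enoate | COC(=O)CC(=O)C(C[C@@H]1OC(C)(C)OC1(C)C)C(=O)/C=C/OC
A7 | alternative 3 | 1-(5-methoxy-2,2-dimethyl-2H-chromen-8-yl)ethanone | CC(=O)c1ccc(OC)c2c1OC(C)(C)C=C2
A8 | alternative 3 | 1-{4-methoxy-2-[(2-methylbut-3-yn-2-yl)oxy]phenyl}ethanone | CC(=O)c1ccc(OC)cc1OC(C)(C)C#C
A9 | alternative 3 | 1-(2-hydroxy-4-methoxyphenyl)ethanone | CC(=O)c1ccc(OC)cc1O
A10 | alternative 3 | 1-[(3S,4S)-3,4-epoxy-5-methoxy-2,2-dimethyl-3,4-dihydro-2H-chromen-8-yl]ethanone | COc1ccc(C(C)=O)c2c1[C@@H]1O[C@@H]1C(C)(C)O2
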